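**Strategy.** The ring is read as a desymmetrised para-quinol. C7a, which carries O1 and the C8 side chain, lies para to the C5 carbonyl, so a 4-alkyl-4-hydroxycyclohexa-2,5-dienone holds C7a on a local symmetry plane between two constitutionally identical enone arms. The key step disconnects the O3–C3a bond and the acetal carbon C2. A chiral-acid-catalysed formaldehyde hemiacetalisation/oxa-Michael cascade closes the dioxolane onto one arm. This makes C7a stereogenic next to the preset C8 centre and differentiates the two ring halves for later vinylogous-ester formation and allylation. The precursor is the prochiral p-quinol obtained by dearomatising an (R)-1,2-diarylpropane phenol.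

Key step: step 5

Atom labels follow the benzodioxole numbering of the target: O1, C2, O3, C3a, C4, C5 (C=O), C6 (allyl), C7, C7a (quaternary); C8 is the side-chain methine.

Assumption: 1 and 2 are taken as catalogue compounds, and the enantiomer of each chiral catalyst (steps 2 and 5) that gives the drawn configuration is fixed by a pilot run with both antipodes.

**Step 1**
Reactants: 1 tert-butyl(4-ethynylphenoxy)dimethylsilane; 2 5-iodo-1,2,3-trimethoxybenzene
Product: 4 tert-butyldimethyl{4-[(1E)-1-(3,4,5-trimethoxyphenyl)prop-1-en-2-yl]phenoxy}silane, via alkenylalane 3 (not isolated)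
Conditions: Me3Al, Cp2ZrCl2 (0.25 equiv), CH2Cl2, 0 °C to rt; volatiles removed; then 2, Pd(PPh3)4 (5 mol%), ZnCl2 (0.2 equiv), THF, rt
Reagents that add atoms: trimethylaluminium, C[Al](C)C
Why: Zr-catalysed syn-carboalumination of the terminal aryl alkyne places CH3 on the internal carbon and Al on the terminal carbon on the same side, and the Pd-catalysed Negishi coupling of alkenylalane 3 with 2 proceeds with retention, so the trisubstituted alkene should form as the E isomer only.

**Step 2**
Reactants: 4 tert-butyldimethyl{4-[(1E)-1-(3,4,5-trimethoxyphenyl)prop-1-en-2-yl]phenoxy}silane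
Product: 5 tert-butyldimethyl{4-[(2R)-1-(3,4,5-trimethoxyphenyl)propan-2-yl]phenoxy}silane
Conditions: H2 (50 bar), [Ir(cod)(tBu-PHOX-type P,N ligand)]BArF (1 mol%), CH2Cl2, rt
Reagents that add atoms: none
Why: Ir–P,N-catalysed asymmetric hydrogenation of an unfunctionalised (E)-α-methylstilbene, the standard substrate class for these catalysts, sets C8 by catalyst-controlled face selection, while the silyl ether and both arenes are inert.

**Step 3**
Reactants: 5 tert-butyldimethyl{4-[(2R)-1-(3,4,5-trimethoxyphenyl)propan-2-yl]phenoxy}silane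
Product: 6 4-[(2R)-1-(3,4,5-trimethoxyphenyl)propan-2-yl]phenol
Conditions: TBAF (1.1 equiv), AcOH (1.1 equiv), THF, 0 °C
Reagents that add atoms: none
Why: Fluoride-induced cleavage of an aryl silyl ether under buffered conditions, which cannot touch the non-acidic C8 centre or the methyl ethers.

**Step 4**
Reactants: 6 4-[(2R)-1-(3,4,5-trimethoxyphenyl)propan-2-yl]phenol
Product: 8 4-hydroxy-4-[(2R)-1-(3,4,5-trimethoxyphenyl)propan-2-yl]cyclohexa-2,5-dien-1-one, via hydroperoxydienone 7 (not isolated)
Conditions: Oxone, NaHCO3, MeCN/H2O, rt; then Me2S, rt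
Reagents that add atoms: Oxone (potassium peroxymonosulfate), [K+].[O-]S(=O)(=O)OO
Why: Oxidative dearomatisation of a 4-alkylphenol by singlet oxygen generated in situ from buffered peroxymonosulfate gives the para-hydroperoxydienone 7, whose O–O bond is reduced by the sulfide, and the carbinol carbon is not yet stereogenic because the two enone arms are identical.

**Step 5**
Reactants: 8 4-hydroxy-4-[(2R)-1-(3,4,5-trimethoxyphenyl)propan-2-yl]cyclohexa-2,5-dien-1-one
Product: 10 (3aR,7aS)-7a-[(2R)-1-(3,4,5-trimethoxyphenyl)propan-2-yl]-3a,7a-dihydro-1,3-benzodioxol-5(4H)-one (cis-fused, enone at C6=C7), via formaldehyde hemiacetal 9 (not isolated)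
Conditions: (CH2O)n (3 equiv), (R)-TRIP (10 mol%), ClCH2CH2Cl, 40 °C
Reagents that add atoms: formaldehyde (as paraformaldehyde), C=O
Why: The weak chiral Brønsted acid first lets the tertiary hydroxyl of 8 add to formaldehyde (hemiacetal 9) and then, hydrogen-bonded both to the hemiacetal OH and to the dienone carbonyl, guides the intramolecular oxa-Michael addition of that OH to the β-carbon of one enone arm. The closest known reaction type is the Brønsted-acid-catalysed acetalisation/oxa-Michael desymmetrisation of p-quinols with aldehydes to 1,3-dioxolanes. The dioxolane is closed in the 5-exo-trig mode by the O3–C3a bond, and the three-atom O1–C2–O3 tether can reach C3a only from the face that carries O1, so the cis ring fusion (O3 cis to O1, H-3a cis to the side chain) is fixed by the substrate. C7a, until then on the local symmetry plane of the dienone, becomes stereogenic through the choice of arm, and this choice is made by the chiral phosphate pocket acting together with the fixed (R)-C8 centre. The step therefore needs diastereotopic-arm selectivity only: the quaternary carbon leaves no other hydroxyl or enolisable site, the weak acid should not drive hydroxymethylation of the trimethoxyarene or a dienone–phenol rearrangement, and because C8 is already a single enantiomer the wrong-arm product would be a separable diastereomer. The C3a centre is auxiliary and is erased in step 6.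

**Step 6**
Reactants: 10 (3aR,7aS)-7a-[(2R)-1-(3,4,5-trimethoxyphenyl)propan-2-yl]-3a,7a-dihydro-1,3-benzodioxol-5(4H)-one
Product: 12 (7aS)-7a-[(2R)-1-(3,4,5-trimethoxyphenyl)propan-2-yl]-1,3-benzodioxol-5(7aH)-one, via trimethylsilyl dienol ether 11 (not isolated)
Conditions: TMSOTf, Et3N, CH2Cl2, −78 to 0 °C; then Pd(OAc)2 (1.1 equiv), MeCN, rt
Reagents that add atoms: none
Why: Soft enolisation can occur only at C4 because C7a is quaternary, and Saegusa–Ito oxidation of silyl dienol ether 11 (Pd(II) enolate, β-hydride elimination of H-3a) should give the cross-conjugated dienone with the vinylogous ester in place and C7a untouched.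

**Step 7**
Reactants: 12 (7aS)-7a-[(2R)-1-(3,4,5-trimethoxyphenyl)propan-2-yl]-1,3-benzodioxol-5(7aH)-one
Product: 13 (7aR)-7a-[(2R)-1-(3,4,5-trimethoxyphenyl)propan-2-yl]-6,7-dihydro-1,3-benzodioxol-5(7aH)-one
Conditions: H2 (1 atm), RhCl(PPh3)3 (5 mol%), benzene/EtOH, rt
Reagents that add atoms: none
Why: Homogeneous Rh(I) hydrogenation distinguishes the disubstituted C6=C7 enone bond from the trisubstituted, oxygen-bearing C3a=C4 bond, the selectivity known for 1,4-dien-3-ones, and the change of the C7a descriptor from S to R reflects only the new CIP ranking of C7.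

**Step 8**
Reactants: 13 (7aR)-7a-[(2R)-1-(3,4,5-trimethoxyphenyl)propan-2-yl]-6,7-dihydro-1,3-benzodioxol-5(7aH)-one
Product: 15 (6R,7aR)-6-(prop-2-en-1-yl)-7a-[(2R)-1-(3,4,5-trimethoxyphenyl)propan-2-yl]-6,7-dihydro-1,3-benzodioxol-5(7aH)-one, via lithium dienolate 14 (not isolated)
Conditions: LDA (1.1 equiv), THF, −78 °C; allyl bromide, DMPU, −78 to −30 °C
Reagents that add atoms: allyl bromide, C=CCBr
Why: Stork–Danheiser α'-alkylation, in which LDA deprotonates the vinylogous ester kinetically at C6 (no γ-hydrogen exists) and allyl bromide should approach dienolate 14 anti to the pseudo-axial C8 side chain on C7a (O1 is held pseudo-equatorial by the dioxolane), giving the 6R epimer with equatorial allyl trans to the side chain, which is also the thermodynamically favoured epimer.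

**Compound list**
1 | tert-butyl(4-ethynylphenoxy)dimethylsilane | C#Cc1ccc(O[Si](C)(C)C(C)(C)C)cc1 | starting material
2 | 5-iodo-1,2,3-trimethoxybenzene | COc1cc(I)cc(OC)c1OC | starting material
3 | [(1E)-2-{4-[(tert-butyldimethylsilyl)oxy]phenyl}prop-1-en-1-yl]dimethylalane | C/C(=C\[Al](C)C)c1ccc(O[Si](C)(C)C(C)(C)C)cc1 | intermediate
4 | tert-butyldimethyl{4-[(1E)-1-(3,4,5-trimethoxyphenyl)prop-1-en-2-yl]phenoxy}silane | C/C(=C\c1cc(OC)c(OC)c(OC)c1)c1ccc(O[Si](C)(C)C(C)(C)C)cc1 | intermediate
5 | tert-butyldimethyl{4-[(2R)-1-(3,4,5-trimethoxyphenyl)propan-2-yl]phenoxy}silane | C[C@H](Cc1cc(OC)c(OC)c(OC)c1)c1ccc(O[Si](C)(C)C(C)(C)C)cc1 | intermediate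
6 | 4-[(2R)-1-(3,4,5-trimethoxyphenyl)propan-2-yl]phenol | C[C@H](Cc1cc(OC)c(OC)c(OC)c1)c1ccc(O)cc1 | intermediate
7 | 4-hydroperoxy-4-[(2R)-1-(3,4,5-trimethoxyphenyl)propan-2-yl]cyclohexa-2,5-dien-1-one | C[C@H](Cc1cc(OC)c(OC)c(OC)c1)C1(OO)C=CC(=O)C=C1 | intermediate
8 | 4-hydroxy-4-[(2R)-1-(3,4,5-trimethoxyphenyl)propan-2-yl]cyclohexa-2,5-dien-1-one | C[C@H](Cc1cc(OC)c(OC)c(OC)c1)C1(O)C=CC(=O)C=C1 | intermediate
9 | 4-(hydroxymethoxy)-4-[(2R)-1-(3,4,5-trimethoxyphenyl)propan-2-yl]cyclohexa-2,5-dien-1-one | C[C@H](Cc1cc(OC)c(OC)c(OC)c1)C1(OCO)C=CC(=O)C=C1 | intermediate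
10 | (3aR,7aS)-7a-[(2R)-1-(3,4,5-trimethoxyphenyl)propan-2-yl]-3a,7a-dihydro-1,3-benzodioxol-5(4H)-one | O=C1C=C[C@]2([C@H](C)Cc3cc(OC)c(OC)c(OC)c3)OCO[C@@H]2C1 | intermediate
11 | trimethyl({(3aR,7aS)-7a-[(2R)-1-(3,4,5-trimethoxyphenyl)propan-2-yl]-3a,7a-dihydro-1,3-benzodioxol-5-yl}oxy)silane | C[Si](C)(C)OC1=C[C@H]2OCO[C@]2(C=C1)[C@H](C)Cc1cc(OC)c(OC)c(OC)c1 | intermediate
12 | (7aS)-7a-[(2R)-1-(3,4,5-trimethoxyphenyl)propan-2-yl]-1,3-benzodioxol-5(7aH)-one | O=C1C=C[C@]2([C@H](C)Cc3cc(OC)c(OC)c(OC)c3)OCOC2=C1 | intermediate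
13 | (7aR)-7a-[(2R)-1-(3,4,5-trimethoxyphenyl)propan-2-yl]-6,7-dihydro-1,3-benzodioxol-5(7aH)-one | O=C1CC[C@]2([C@H](C)Cc3cc(OC)c(OC)c(OC)c3)OCOC2=C1 | intermediate
14 | lithium (7aR)-7a-[(2R)-1-(3,4,5-trimethoxyphenyl)propan-2-yl]-7,7a-dihydro-1,3-benzodioxol-5-olate (C5=C6 dienolate) | [Li]OC1=CC[C@]2([C@H](C)Cc3cc(OC)c(OC)c(OC)c3)OCOC2=C1 | intermediate
15 | (6R,7aR)-6-(prop-2-en-1-yl)-7a-[(2R)-1-(3,4,5-trimethoxyphenyl)propan-2-yl]-6,7-dihydro-1,3-benzodioxol-5(7aH)-one | C=CC[C@@H]1C[C@]2([C@H](C)Cc3cc(OC)c(OC)c(OC)c3)OCOC2=CC1=O | target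

Total step count: 8. Longest linear sequence: 8 steps (1 to 15).

**Steps most likely to fail**

Step 5. The chiral acid may not distinguish the two diastereotopic enone arms of hemiacetal 9, because the formaldehyde tether offers the catalyst no substituent to grip. The cascade is also reversible, so formaldehyde may be lost again. The fallback sets out from 8 and comes back at 10, and it makes the O3–C3a bond first with boron as the tether. Quinol 8 is condensed with phenylboronic acid in the presence of a chiral bifunctional amine–thiourea catalyst (4 Å MS, toluene, rt). The boronic acid hemiester then delivers its B–OH oxygen to one enone arm (boronate-tethered oxa-Michael addition, known for γ-hydroxy enones). This should give the cis-fused cyclic boronate (3aR,7aS)-2-phenyl-7a-[(2R)-1-(3,4,5-trimethoxyphenyl)propan-2-yl]-3a,7a-dihydro-1,3,2-benzodioxaborol-5(4H)-one F1. Transesterification with diethanolamine should free the cis-diol (4S,5R)-4,5-dihydroxy-4-[(2R)-1-(3,4,5-trimethoxyphenyl)propan-2-yl]cyclohex-2-en-1-one F2. The diol is closed to 10 with dimethoxymethane and catalytic TMSOTf (CH2Cl2, 0 °C).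

Step 6. The C4 enol derivative or the palladium enolate may expel the β-alkoxy group (retro-oxa-Michael opening of the dioxolane and loss of formaldehyde) instead of undergoing β-hydride elimination. The fallback sets out from 10 and comes back at 12, and it uses a selenoxide elimination that can only remove a hydrogen. Ketone 10 is selenenylated at C4 through its enol with PhSeCl in EtOAc at rt, without an enolate or a metal. This should give (3aS,7aS)-4-(phenylselanyl)-7a-[(2R)-1-(3,4,5-trimethoxyphenyl)propan-2-yl]-3a,7a-dihydro-1,3-benzodioxol-5(4H)-one F3 as a mixture of C4 epimers. Oxidation with H2O2/pyridine (CH2Cl2, 0 °C) and syn-elimination of the selenoxide toward H-3a, the only β-hydrogen, should give 12.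

Step 8. Allyl bromide may attack dienolate 14 with insufficient facial selectivity, and proton exchange between product and enolate may lead to double allylation. The fallback sets out from 13 and comes back at 15, and it forms the C6–allyl bond by a Tsuji decarboxylative allylation. The dienolate is O-acylated with allyl chloroformate (LiHMDS, TMEDA, THF, −78 °C) to give allyl (7aR)-7a-[(2R)-1-(3,4,5-trimethoxyphenyl)propan-2-yl]-7,7a-dihydro-1,3-benzodioxol-5-yl carbonate F4. Pd2(dba)3 with a chiral P,N ligand (THF, rt) then releases CO2 and recombines the enolate and the π-allyl fragment regiospecifically at C6. This allows ligand control of the face and excludes a second allylation. Any residual 6S epimer, which carries the axial allyl group, could be equilibrated with base toward 15.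

**Further compounds**
F1 | step 5 | (3aR,7aS)-2-phenyl-7a-[(2R)-1-(3,4,5-trimethoxyphenyl)propan-2-yl]-3a,7a-dihydro-1,3,2-benzodioxaborol-5(4H)-one | O=C1C=C[C@]2([C@H](C)Cc3cc(OC)c(OC)c(OC)c3)OB(c3ccccc3)O[C@@H]2C1
F2 | step 5 | (4S,5R)-4,5-dihydroxy-4-[(2R)-1-(3,4,5-trimethoxyphenyl)propan-2-yl]cyclohex-2-en-1-one | O=C1C=C[C@@](O)([C@H](C)Cc2cc(OC)c(OC)c(OC)c2)[C@H](O)C1
F3 | step 6 | (3aS,7aS)-4-(phenylselanyl)-7a-[(2R)-1-(3,4,5-trimethoxyphenyl)propan-2-yl]-3a,7a-dihydro-1,3-benzodioxol-5(4H)-one (C4 epimers) | O=C1C=C[C@]2([C@H](C)Cc3cc(OC)c(OC)c(OC)c3)OCO[C@@H]2C1[Se]c1ccccc1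
F4 | step 8 | allyl (7aR)-7a-[(2R)-1-(3,4,5-trimethoxyphenyl)propan-2-yl]-7,7a-dihydro-1,3-benzodioxol-5-yl carbonate | C=CCOC(=O)OC1=CC[C@]2([C@H](C)Cc3cc(OC)c(OC)c(OC)c3)OCOC2=C1
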